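**Plan** (labdane numbering)
- Retrosynthesis: the two acetates come off first. Then C3–C4 of ring A is cut, C4 is joined to C7 instead, C8 becomes an exocyclic C8=C17 methylene and C3 an aldehyde.
- Enabling feature: in ring B, C5 (which carries the gem-dimethyl carbon C4) and the alkene carbon C7 flank C6 in a 1,3 relation. This is the trace left when a pinane cyclobutane (C4 bridging C5 and C7) is opened from a radical at C8.
- Further cuts: C8=C17 (ketone methylenation), C9–C11 (aldol condensation, then C=C hydrogenation) and C10–C1 (conjugate addition). These lead back to (1R,5R)-verbenone, a C1–C3 silyloxypropyl Grignard reagent and a C11–C15 aldehyde.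
- Forward: ring B arrives with verbenone; the tether, the side chain and C17 are attached in that order; ring A closes last, in the cascade that also opens the cyclobutane and places the C7=C8 alkene.
- Stereochemistry: C5 from verbenone; C10 and C9 from approach anti to the gem-dimethyl bridge (cuprate, then H2); C13 from methyl hydrogen (R)-3-methylglutarate; C3 from the chair of the radical closure.

Key step: step 11

Remark: labdane numbering is used throughout; in the pinane-type intermediates β is the face of ring B carrying the C4 bridge and C20, α the opposite face; the alkene geometry of 13 and the C9/C11 configurations of 11 and 12 are inconsequential and left undefined; bromide 5 is taken as a purchased reagent.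

**Step 1**
Reactants: 1 methyl hydrogen (R)-3-methylglutarate
Product: 2 methyl (3R)-5-hydroxy-3-methylpentanoate
Conditions: BH3·SMe2, THF, 0 °C → rt; then MeOH
Reagents that add atoms: none
Why: Chemoselective borane reduction of a carboxylic acid, which reacts through its acyloxyborane far faster than the methyl ester, should leave the C13 stereocentre untouched.

**Step 2**
Reactants: 2 methyl (3R)-5-hydroxy-3-methylpentanoate
Product: 3 methyl (3R)-5-(tert-butyldiphenylsilyloxy)-3-methylpentanoate
Conditions: TBDPSCl, imidazole, CH2Cl2, rt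
Reagents that add atoms: tert-butyl(chloro)diphenylsilane (TBDPSCl), CC(C)(C)[Si](Cl)(c1ccccc1)c1ccccc1
Why: Imidazole-promoted silylation of the primary alcohol forestalls lactonisation and installs a silyl ether robust enough to outlast the later cleavage of a tert-butyldimethylsilyl ether.

**Step 3**
Reactants: 3 methyl (3R)-5-(tert-butyldiphenylsilyloxy)-3-methylpentanoate
Product: 4 (3R)-5-(tert-butyldiphenylsilyloxy)-3-methylpentanal
Conditions: i-Bu2AlH, CH2Cl2, −78 °C; then MeOH, aq. KNaC4H4O6 (tartrate)
Reagents that add atoms: none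
Why: Partial ester reduction by i-Bu2AlH at −78 °C should stop at the tetrahedral aluminium hemiacetal, which releases the aldehyde only on work-up; the stereocentre is β to the carbonyl and cannot epimerise.

**Step 4**
Reactants: 5 (3-bromopropoxy)(tert-butyl)dimethylsilane; 6 (1R,5R)-verbenone
Product: 9 (1R,4R,5R)-4-[3-(tert-butyldimethylsilyloxy)propyl]-4,6,6-trimethylbicyclo[3.1.1]heptan-2-one, via Grignard reagent 7 (not isolated), via trimethylsilyl enol ether 8 (not isolated)
Conditions: Mg, THF, rt; then 6, CuBr·SMe2 (10 mol %), Me3SiCl, THF, −78 → −20 °C; then K2CO3 (cat.), MeOH, rt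
Reagents that add atoms: none
Why: Copper-catalysed, Me3SiCl-accelerated conjugate addition of a Grignard reagent to the β,β-disubstituted enone should deliver the C1–C3 tether to C10 from the face opposite the gem-dimethyl bridge (tether α, C20 methyl β), and methanolysis of enol ether 8 returns the ketone.

**Step 5**
Reactants: 9 (1R,4R,5R)-4-[3-(tert-butyldimethylsilyloxy)propyl]-4,6,6-trimethylbicyclo[3.1.1]heptan-2-one; 4 (3R)-5-(tert-butyldiphenylsilyloxy)-3-methylpentanal
Product: 11 (1R,4S,5S)-4-[3-(tert-butyldimethylsilyloxy)propyl]-3-[(3R)-5-(tert-butyldiphenylsilyloxy)-1-hydroxy-3-methylpentyl]-4,6,6-trimethylbicyclo[3.1.1]heptan-2-one (C9/C11 diastereomer mixture), via lithium enolate 10 (not isolated)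
Conditions: LiN(i-Pr)2, THF, −78 °C; then 4, −78 °C; AcOH quench
Reagents that add atoms: none
Why: Directed aldol addition of a preformed lithium enolate: the ketone can enolise only towards C9 because the other α-carbon is the cyclobutane bridgehead C7, and the new carbinol and C9 centres need no control since both are erased in the next two steps.

**Step 6**
Reactants: 11 aldol adduct
Product: 13 (1R,4S,5S)-4-[3-(tert-butyldimethylsilyloxy)propyl]-3-[(3S)-5-(tert-butyldiphenylsilyloxy)-3-methylpentylidene]-4,6,6-trimethylbicyclo[3.1.1]heptan-2-one, via mesylate 12 (not isolated)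
Conditions: MsCl, Et3N, CH2Cl2, 0 °C; then DBU, rt
Reagents that add atoms: none
Why: Mesylation followed by base-induced E1cB elimination completes the aldol condensation, and any mixture of alkene isomers converges because the double bond is saturated next.

**Step 7**
Reactants: 13 C9=C11 enone
Product: 14 (1R,3R,4S,5S)-4-[3-(tert-butyldimethylsilyloxy)propyl]-3-[(3S)-5-(tert-butyldiphenylsilyloxy)-3-methylpentyl]-4,6,6-trimethylbicyclo[3.1.1]heptan-2-one
Conditions: H2 (3 bar), Pd/C, EtOAc, rt
Reagents that add atoms: none
Why: Heterogeneous catalytic hydrogenation of the enone C=C should place hydrogen on C9 from the α-face, away from the gem-dimethyl bridge whose inner methyl roofs the β-face, so the side chain ends up β; silyl ethers, ketone and cyclobutane are inert.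

**Step 8**
Reactants: 14 C9-alkylated ketone
Product: 15 tert-butyl{3-[(1R,3S,4S,5S)-3-{(3S)-5-(tert-butyldiphenylsilyloxy)-3-methylpentyl}-4,6,6-trimethyl-2-methylidenebicyclo[3.1.1]heptan-4-yl]propoxy}dimethylsilane
Conditions: Cp2TiMe2, toluene, 70 °C, dark
Reagents that add atoms: dimethyltitanocene (Cp2TiMe2), C[Ti](C)(C1C=CC=C1)C1C=CC=C1
Why: Petasis methylenation uses a small, non-basic titanium methylidene and should therefore convert the hindered, enolisable C8 ketone into the C8=C17 methylene without epimerising C9.

**Step 9**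
Reactants: 15 bis-silyl ether with the C8=C17 methylene
Product: 16 3-[(1R,3S,4S,5S)-3-{(3S)-5-(tert-butyldiphenylsilyloxy)-3-methylpentyl}-4,6,6-trimethyl-2-methylidenebicyclo[3.1.1]heptan-4-yl]propan-1-ol
Conditions: PPTS (cat.), MeOH, 25–40 °C
Reagents that add atoms: none
Why: Acid-catalysed methanolysis (selective desilylation) removes a primary tert-butyldimethylsilyl ether much faster than a primary tert-butyldiphenylsilyl ether, and the pyridinium salt is too weak an acid to protonate the strained methylenecyclobutane.

**Step 10**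
Reactants: 16 primary alcohol
Product: 17 3-[(1R,3S,4S,5S)-3-{(3S)-5-(tert-butyldiphenylsilyloxy)-3-methylpentyl}-4,6,6-trimethyl-2-methylidenebicyclo[3.1.1]heptan-4-yl]propanal [(13S)-15-(tert-butyldiphenylsilyloxy)-4,7-cyclo-3,4-secolabd-8(17)-en-3-al]
Conditions: Dess–Martin periodinane, NaHCO3, CH2Cl2, 0 °C → rt
Reagents that add atoms: none
Why: Dess–Martin oxidation under buffered conditions should take the primary alcohol to the aldehyde without touching the 1,1-disubstituted alkene or the silyl ether.

**Step 11**
Reactants: 17 pinane-type aldehyde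
Product: 21 (3S,5R,9S,10R,13S)-15-(tert-butyldiphenylsilyloxy)labd-7-en-3-ol (the 3β-alcohol), via C8 radical 18 (not isolated), via ring-opened C4 radical 19 (not isolated), via C3 alkoxyl radical 20 (not isolated)
Conditions: Fe(acac)3 (30 mol %), PhSiH3 (2.5 equiv, added slowly), degassed EtOH, 60 °C, 0.01 M
Reagents that add atoms: none
Why: Proposed new method: an iron hydride formed from Fe(acac)3 and PhSiH3 should deliver a hydrogen atom to C17, the terminal carbon of the exocyclic alkene; the tertiary cyclobutylcarbinyl radical 18 should then release ring strain by β-scission of C4–C7, the only cleavage that leaves a tertiary radical, and radical 19 should add to the C3 aldehyde to give alkoxyl radical 20, which divalent iron and ethanol convert into the alcohol while trivalent iron is returned. The closest known reaction types are the hydrogen-atom-transfer opening of β-pinene-type methylenecyclobutanes and the hydrogen-atom-transfer-initiated cyclization of alkenes onto ketones and aldehydes; their union in one cascade is untested. Ring A closes in the 6-exo-trig mode at the carbonyl carbon (bond C3–C4), while ring B changes from the bicycle to a cyclohexene whose C7=C8 double bond can appear in one position only. The ring fusion is fixed beforehand, because C5–C4 and C10–C1 are trans on ring B and become the two equatorial bonds of a chair transition state; C3 is therefore the only new stereocentre, and it is set by the carbonyl oxygen taking the equatorial site of that chair, clear of the axial hydrogens on C1 and C5, which gives the 3β-alcohol. The step needs scission to outrun reduction of 18, closure to outrun reduction of 19, capture of 20 to outrun its reversal, and hydrogen-atom transfer to the 1,1-disubstituted alkene in preference to the trisubstituted alkene of the product; cyclobutane strain, the pre-set trans-diequatorial geometry, high dilution with slow silane addition and the lower reactivity of trisubstituted alkenes should secure these.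

**Step 12**
Reactants: 21 (3S,5R,9S,10R,13S)-15-(tert-butyldiphenylsilyloxy)labd-7-en-3-ol
Product: 22 (3S,5R,9S,10R,13S)-labd-7-ene-3,15-diol
Conditions: Bu4NF, THF, rt
Reagents that add atoms: none
Why: Fluoride-induced desilylation, driven by the strength of the Si–F bond, should free the C15 alcohol without affecting the trisubstituted alkene or any stereocentre.

**Step 13**
Reactants: 22 (3S,5R,9S,10R,13S)-labd-7-ene-3,15-diol
Product: 23 (3S,5R,9S,10R,13S)-labd-7-ene-3,15-diyl diacetate (CNP0251773.1)
Conditions: Ac2O, pyridine, DMAP (cat.), CH2Cl2, rt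
Reagents that add atoms: acetic anhydride, CC(=O)OC(C)=O
Why: DMAP-catalysed acetylation with excess anhydride should esterify both the primary C15 hydroxyl and the hindered equatorial C3 hydroxyl with retention at every stereocentre.

**Compound list**

1 | methyl hydrogen (R)-3-methylglutarate | OC(=O)C[C@@H](C)CC(=O)OC | starting material
2 | methyl (3R)-5-hydroxy-3-methylpentanoate | OCC[C@@H](C)CC(=O)OC | intermediate
3 | methyl (3R)-5-(tert-butyldiphenylsilyloxy)-3-methylpentanoate | CC(C)(C)[Si](c1ccccc1)(c1ccccc1)OCC[C@@H](C)CC(=O)OC | intermediate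
4 | (3R)-5-(tert-butyldiphenylsilyloxy)-3-methylpentanal | CC(C)(C)[Si](c1ccccc1)(c1ccccc1)OCC[C@@H](C)CC=O | intermediate
5 | (3-bromopropoxy)(tert-butyl)dimethylsilane | BrCCCO[Si](C)(C)C(C)(C)C | starting material
6 | (1R,5R)-verbenone | O=C1[C@@H]2C[C@@H](C2(C)C)C(C)=C1 | starting material
7 | [3-(tert-butyldimethylsilyloxy)propyl]magnesium bromide | CC(C)(C)[Si](C)(C)OCCC[Mg]Br | intermediate (not isolated)
8 | trimethylsilyl enol ether of 9 (C8–OSiMe3, C8=C9; stereocentres as in 9) | C[Si](C)(C)OC1=C[C@@](C)(CCCO[Si](C)(C)C(C)(C)C)[C@H]2C[C@@H]1C2(C)C | intermediate (not isolated)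
9 | (1R,4R,5R)-4-[3-(tert-butyldimethylsilyloxy)propyl]-4,6,6-trimethylbicyclo[3.1.1]heptan-2-one (tether anti to the gem-dimethyl bridge) | O=C1[C@@H]2C[C@@H](C2(C)C)[C@](C)(CCCO[Si](C)(C)C(C)(C)C)C1 | intermediate
10 | lithium enolate of 9 (C8–OLi, C8=C9) | [Li]OC1=C[C@@](C)(CCCO[Si](C)(C)C(C)(C)C)[C@H]2C[C@@H]1C2(C)C | intermediate (not isolated)
11 | (1R,4S,5S)-4-[3-(tert-butyldimethylsilyloxy)propyl]-3-[(3R)-5-(tert-butyldiphenylsilyloxy)-1-hydroxy-3-methylpentyl]-4,6,6-trimethylbicyclo[3.1.1]heptan-2-one (C9/C11 mixture) | CC(C)(C)[Si](c1ccccc1)(c1ccccc1)OCC[C@@H](C)CC(O)C1C(=O)[C@@H]2C[C@@H](C2(C)C)[C@]1(C)CCCO[Si](C)(C)C(C)(C)C | intermediate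
12 | C11 methanesulfonate of 11 | CC(C)(C)[Si](c1ccccc1)(c1ccccc1)OCC[C@@H](C)CC(OS(C)(=O)=O)C1C(=O)[C@@H]2C[C@@H](C2(C)C)[C@]1(C)CCCO[Si](C)(C)C(C)(C)C | intermediate (not isolated)
13 | (1R,4S,5S)-4-[3-(tert-butyldimethylsilyloxy)propyl]-3-[(3S)-5-(tert-butyldiphenylsilyloxy)-3-methylpentylidene]-4,6,6-trimethylbicyclo[3.1.1]heptan-2-one (C9=C11 geometry undefined) | CC(C)(C)[Si](c1ccccc1)(c1ccccc1)OCC[C@@H](C)CC=C1C(=O)[C@@H]2C[C@@H](C2(C)C)[C@]1(C)CCCO[Si](C)(C)C(C)(C)C | intermediate
14 | (1R,3R,4S,5S)-4-[3-(tert-butyldimethylsilyloxy)propyl]-3-[(3S)-5-(tert-butyldiphenylsilyloxy)-3-methylpentyl]-4,6,6-trimethylbicyclo[3.1.1]heptan-2-one (side chain syn to the bridge, H9 α) | CC(C)(C)[Si](c1ccccc1)(c1ccccc1)OCC[C@@H](C)CC[C@H]1C(=O)[C@@H]2C[C@@H](C2(C)C)[C@]1(C)CCCO[Si](C)(C)C(C)(C)C | intermediate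
15 | tert-butyl{3-[(1R,3S,4S,5S)-3-{(3S)-5-(tert-butyldiphenylsilyloxy)-3-methylpentyl}-4,6,6-trimethyl-2-methylidenebicyclo[3.1.1]heptan-4-yl]propoxy}dimethylsilane | CC(C)(C)[Si](c1ccccc1)(c1ccccc1)OCC[C@@H](C)CC[C@H]1C(=C)[C@@H]2C[C@@H](C2(C)C)[C@]1(C)CCCO[Si](C)(C)C(C)(C)C | intermediate
16 | 3-[(1R,3S,4S,5S)-3-{(3S)-5-(tert-butyldiphenylsilyloxy)-3-methylpentyl}-4,6,6-trimethyl-2-methylidenebicyclo[3.1.1]heptan-4-yl]propan-1-ol | CC(C)(C)[Si](c1ccccc1)(c1ccccc1)OCC[C@@H](C)CC[C@H]1C(=C)[C@@H]2C[C@@H](C2(C)C)[C@]1(C)CCCO | intermediate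
17 | 3-[(1R,3S,4S,5S)-3-{(3S)-5-(tert-butyldiphenylsilyloxy)-3-methylpentyl}-4,6,6-trimethyl-2-methylidenebicyclo[3.1.1]heptan-4-yl]propanal | CC(C)(C)[Si](c1ccccc1)(c1ccccc1)OCC[C@@H](C)CC[C@H]1C(=C)[C@@H]2C[C@@H](C2(C)C)[C@]1(C)CCC=O | intermediate (key-step precursor)
18 | C8-centred tertiary radical of 17 (C17 now methyl, cyclobutane intact) | CC(C)(C)[Si](c1ccccc1)(c1ccccc1)OCC[C@@H](C)CC[C@H]1[C](C)[C@@H]2C[C@@H](C2(C)C)[C@]1(C)CCC=O | intermediate (not isolated)
19 | C4-centred tertiary radical (C4–C7 cleaved, C7=C8 alkene, C3 aldehyde) | CC(C)(C)[Si](c1ccccc1)(c1ccccc1)OCC[C@@H](C)CC[C@H]1C(C)=CC[C@@H]([C](C)C)[C@]1(C)CCC=O | intermediate (not isolated)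
20 | C3 alkoxyl radical of 21 | CC(C)(C)[Si](c1ccccc1)(c1ccccc1)OCC[C@@H](C)CC[C@H]1C(C)=CC[C@H]2C(C)(C)[C@@H]([O])CC[C@]12C | intermediate (not isolated)
21 | (3S,5R,9S,10R,13S)-15-(tert-butyldiphenylsilyloxy)labd-7-en-3-ol (3β-OH) | CC(C)(C)[Si](c1ccccc1)(c1ccccc1)OCC[C@@H](C)CC[C@H]1C(C)=CC[C@H]2C(C)(C)[C@@H](O)CC[C@]12C | intermediate (key-step product)
22 | (3S,5R,9S,10R,13S)-labd-7-ene-3,15-diol | OCC[C@@H](C)CC[C@H]1C(C)=CC[C@H]2C(C)(C)[C@@H](O)CC[C@]12C | intermediate
23 | (3S,5R,9S,10R,13S)-labd-7-ene-3,15-diyl diacetate | CC(=O)OCC[C@@H](C)CC[C@H]1C(C)=CC[C@H]2C(C)(C)[C@@H](OC(C)=O)CC[C@]12C | target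

**Step count**

Total steps: 13. Longest linear sequence: 12 steps (1 → 4 by steps 1–3, then steps 5–13); the verbenone branch to 23 is 10 steps.

**Steps most likely to fail**

1. Step 11 (Proposed new method). The C4 radical may be reduced before it closes, or the alkoxyl radical may fragment back before it is reduced, so that material drains into ring-opened, uncyclised products. The silane may also reduce the aldehyde, the product alkene may undergo a second hydrogen-atom transfer, and the oxygen may partly take the axial site at C3. The fallback divides the cascade into two known radical reactions.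
   - It sets out from aldehyde 17. Cobalt-mediated hydrogen-atom-transfer hydrochlorination (Co(acac)2, t-BuOOH, Et3SiH, TsCl, i-PrOH) should open the cyclobutane in the same way and trap the C4 radical by chlorine-atom transfer, giving (13S)-15-(tert-butyldiphenylsilyloxy)-4-chloro-3,4-secolabd-7-en-3-al F1.
   - Slow addition of Bu3SnH and AIBN to F1 in benzene at 80 °C should regenerate the C4 radical in a chain process. The stannane is a much faster hydrogen donor than the iron system and should capture the alkoxyl radical after 6-exo closure, which returns the route to 21.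
   - Should either closure leave an unfavourable ratio at C3, the mixture would be oxidised with Dess–Martin periodinane to (13S)-15-(tert-butyldiphenylsilyloxy)labd-7-en-3-one F2 and reduced with NaBH4 in MeOH. Axial hydride attack on the 4,4-dimethyl-3-ketone should give the equatorial 3β-alcohol 21.

2. Step 8. Steric shielding of the C8 carbonyl between the bridgehead C7 and the substituted C9 may prevent addition of the titanium methylidene, and prolonged heating may enolise the ketone and erode the C9 configuration. The fallback is a Peterson olefination, which replaces the carbene transfer by addition and elimination. It sets out from ketone 14: Me3SiCH2Li with CeCl3 (THF, −78 °C) adds a small, weakly basic nucleophile to give the β-hydroxysilane (1R,3R,4S,5S)-4-[3-(tert-butyldimethylsilyloxy)propyl]-3-[(3S)-5-(tert-butyldiphenylsilyloxy)-3-methylpentyl]-4,6,6-trimethyl-2-(trimethylsilylmethyl)bicyclo[3.1.1]heptan-2-ol F3 (C8 configuration immaterial). KH in THF then induces syn-elimination and returns the route to 15.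

3. Step 7. Hydrogen may be delivered to the wrong face of C9 if the α-tether on C10 shields the catalyst more than the bridge does, which would give the C9 epimer. A carbon electrophile would follow the same facial bias and would then land on the β-face, so the fallback introduces the chain by enolate alkylation.
   - It sets out from aldehyde 4, which is reduced with NaBH4 in MeOH to (3S)-5-(tert-butyldiphenylsilyloxy)-3-methylpentan-1-ol F4.
   - F4 is converted with I2, PPh3 and imidazole into (3R)-tert-butyl(5-iodo-3-methylpentyloxy)diphenylsilane F5.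
   - Lithium enolate 10 (from 9 and LiN(i-Pr)2, THF, −78 °C) is alkylated with F5 in the presence of DMPU (−78 → 0 °C). This returns the route directly to 14 and bypasses 11–13.

**Further compounds**

F1 | step 11 | (13S)-15-(tert-butyldiphenylsilyloxy)-4-chloro-3,4-secolabd-7-en-3-al | CC(C)(C)[Si](c1ccccc1)(c1ccccc1)OCC[C@@H](C)CC[C@H]1C(C)=CC[C@@H](C(C)(C)Cl)[C@]1(C)CCC=O
F2 | step 11 | (13S)-15-(tert-butyldiphenylsilyloxy)labd-7-en-3-one | CC(C)(C)[Si](c1ccccc1)(c1ccccc1)OCC[C@@H](C)CC[C@H]1C(C)=CC[C@H]2C(C)(C)C(=O)CC[C@]12C
F3 | step 8 | β-hydroxysilane from 14 (C8 bearing OH and CH2SiMe3) | CC(C)(C)[Si](c1ccccc1)(c1ccccc1)OCC[C@@H](C)CC[C@H]1C(O)(C[Si](C)(C)C)[C@@H]2C[C@@H](C2(C)C)[C@]1(C)CCCO[Si](C)(C)C(C)(C)C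
F4 | step 7 | (3S)-5-(tert-butyldiphenylsilyloxy)-3-methylpentan-1-ol | CC(C)(C)[Si](c1ccccc1)(c1ccccc1)OCC[C@@H](C)CCO
F5 | step 7 | (3R)-tert-butyl(5-iodo-3-methylpentyloxy)diphenylsilane | CC(C)(C)[Si](c1ccccc1)(c1ccccc1)OCC[C@@H](C)CCI
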